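(All runs were computed on assumed constants, noise included.)

Begin with the early readings of zeta, where target climbs while substrate falls, then stops: 53.9% at 6.00 h, 53.7% at 12.0 h. Partner, the limiting reagent at 0.95 equiv, has by then made what target it will make.

| flask | substrate | partner | protic impurity | capture agent | remark | time |
|---|---|---|---|---|---|---|
| zeta | 0.050 M | 0.95 equiv | 0.015 M | 0.050 M | run made earlier |  |
| beta | 0.050 M | 0.95 equiv | 0.015 M | 0.025 M | run made earlier |  |
| theta | 0.050 M | 0.95 equiv | 0.015 M | 0.10 M | run made earlier |  |
| oak | 0.050 M | 0.950 equiv (fed, over 16.0 h) | 0.0150 M | 0.0500 M | a stirred flask in which partner is dosed at a steady rate over 16.0 h without added volume, worked up at 20 h | 20 h |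
| maple | 0.050 M | 0.950 equiv | 0.0150 M | 0.0500 M | one stirred flow tank at steady state, fed with the mixture as stated, mean residence time 20 h |  |
| cedar | 0.050 M | 0.950 equiv | 0.0150 M | 0.0500 M | a closed flask charged with all of it at once and left for 20 h | 20 h |
| elm | 0.050 M (fed, over 16.0 h) | 0.950 equiv | 0.0150 M | 0.0500 M | a stirred flask in which substrate is dosed at a steady rate over 16.0 h without added volume, worked up at 20 h | 20 h |

| run | time / h | open intermediate / % | target / % | substrate / % |
|---|---|---|---|---|
| zeta | 1.00 | 14.0 | 20.5 | 63.8 |
| zeta | 2.00 | 16.6 | 40.6 | 42.0 |
| zeta | 3.00 | 21.1 | 48.1 | 28.5 |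
| zeta | 6.00 | 26.6 | 53.9 | 10.8 |
| zeta | 12.0 | 20.7 | 53.7 | 4.9 |
| beta | 1.33 | 12.9 | 31.8 | 55.1 |
| beta | 2.50 | 12.9 | 51.2 | 33.9 |
| beta | 5.00 | 19.2 | 64.7 | 13.2 |
| beta | 8.00 | 19.9 | 65.5 | 5.0 |
| beta | 15.0 | 14.8 | 65.4 | 2.9 |
| theta | 3.00 | 28.4 | 38.2 | 28.6 |
| theta | 6.00 | 30.8 | 41.4 | 11.2 |
| theta | 10.0 | 24.8 | 41.7 | 6.2 |
| theta | 12.0 | 22.2 | 40.8 | 4.2 |
| theta | 15.0 | 18.1 | 41.2 | 3.8 |

(standard deviation of a reading: 0.5 percentage points)

- percentages count the substrate that a species holds: one homo product counts as two
- the stated concentrations are those of everything mixed, before any reaction; amounts are the same in each set-up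
- what may be going on: partner -> second intermediate; substrate <-> open intermediate; partner + protic impurity -> quenched reagent; open intermediate + second intermediate -> target; 2 open intermediate -> homo product; second intermediate + capture agent -> trapped intermediate
- the feed brings no volume worth counting
- the earlier runs were made in a closed, stirred flask

1. the set-up with the highest amount of open intermediate at the outlet or at the end, in percent of the substrate put in ("none" if the first two lie within 2 percentage points) (oak / maple / cedar / elm / none)
2. amount of open intermediate at the outlet or at the end, in percent of the substrate put in, oak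
3. amount of open intermediate at the outlet or at the end, in percent of the substrate put in, maple
4. amount of open intermediate at the outlet or at the end, in percent of the substrate put in, cedar
5. amount of open intermediate at the outlet or at the end, in percent of the substrate put in, elm

Keep the ledger of that partner first. Target takes the entry that moves with capture agent, 65.4% in beta and 41.2% in theta, and the remaining partner is booked to trapped intermediate and quenched reagent. Now book the substrate of zeta at 12.0 h: target 53.7%, open intermediate 20.7%, substrate 4.9%, and the gap of 20.7% entered as homo product, which closes the books.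

Define the free pool W as c(substrate) plus c(open intermediate), in parts of the charge. Once target stands still, book the loss of W to the pairing into homo product and hold the open share of W fixed, so take the reciprocal of W to rise in a straight line. Call its slope the pool clock 0.243 h⁻¹, read from theta, whose target reads 41.4% at 6.00 h and 41.2% at 15.0 h. Zeta's stretch, shorter than theta's, reads 0.205 h⁻¹, so treat the clock as a reading with that spread. The open share of the pool in theta at 15.0 h reads 82.6%.

Run the clock on cedar, which has zeta's charge: from 25.6% at 12.0 h, W reaches 17.1% at 20 h, so open intermediate is 14.1%. For elm, let the feed fill the pool against the clock and, as a simplification, book nothing to target: this reckoning gives W 48.8% at the end of the feed and, after the remaining time, open intermediate 27.4%. Commit to elm above cedar. The forecast says elm, with oak 3%, maple 15.5%, cedar 14.3% and elm 31%: “Later substrate meets only homo loss”.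

Elm gives 30.2%, above maple 15.4%, cedar 13.5% and oak 2.04%. Its pool at the end of the feed stood at 55.8%, above my 48.8%. Started there, the clock gives W 36.2% at 20 h, against 38.3% in the flask.

    partner → second intermediate (k = 0.0153 min⁻¹)
    substrate ⇌ open intermediate (K = 5.61, k = 0.00753 min⁻¹)
    partner + protic impurity → quenched reagent (k = 0.0994 M⁻¹ min⁻¹)
    open intermediate + second intermediate → target (k = 3.58 M⁻¹ min⁻¹)
    2 open intermediate → homo product (k = 0.0624 M⁻¹ min⁻¹)
    second intermediate + capture agent → trapped intermediate (k = 0.398 M⁻¹ min⁻¹)

Run the pool clock on to 30 h in elm: from the 20 h pool it gives open intermediate 16.4%, and the computed flask holds 16.2%.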